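The disconnection cuts two adjacent bonds on the central benzene ring (ring A): the bond from the ring carbon to the hexanoyl carbonyl carbon and the bond from the neighbouring ring carbon to its hydroxyl oxygen, the ortho-hydroxyaryl ketone motif. Both are formed in one operation when an aryne of ring A inserts into the C–O bond of hexanoic acid. The aryne precursor is a 2-(trimethylsilyl)aryl triflate that already carries both (R)-configured arms; its two other phenol oxygens and both syncarpic enol oxygens are benzyl ethers, so a single neutral hydrogenolysis ends the synthesis. The arms are attached one at a time by catalytic asymmetric Friedel–Crafts-type Michael additions.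

Key step: step 10

Remark on numbering: ring A is numbered C1 (carbon that receives the hexanoyl group), C2 (oxygen-bearing neighbour that becomes the triflate), C3 (isobutyl arm), C4 (oxygen), C5 (isopropyl arm), C6 (oxygen). "Arm" means the benzylic CH(alkyl) carbon with its syncarpic ring; Bn = benzyl.

Assumption: the sense of induction of the cinchona squaramide is not predicted here; the quinine-derived catalyst is written for both (R) centres, and its quinidine-derived pseudoenantiomer is to be used if the first adduct proves to have the opposite configuration.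

Step 1
Reactants: 1 syncarpic acid; 2 2-methylpropanal
Product: 4 2,2,4,4-tetramethyl-6-(2-methylpropylidene)cyclohexane-1,3,5-trione, via Mannich base 3 (not isolated)
Conditions: piperidine (1.05 equiv), CH2Cl2, rt; then 1 M HCl, CH2Cl2/H2O, rt; used at once
Reagents that add atoms: none
Why: Mannich condensation of the cyclic 1,3-dione with the aldehyde and piperidine masks the reactive alkylidene from a second molecule of 1, and acid then eliminates the amine to release the alkylidene trione, which has no stereocentre.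

Step 2
Reactants: 1 syncarpic acid; 5 3-methylbutanal
Product: 7 2,2,4,4-tetramethyl-6-(3-methylbutylidene)cyclohexane-1,3,5-trione, via Mannich base 6 (not isolated)
Conditions: piperidine (1.05 equiv), CH2Cl2, rt; then 1 M HCl, CH2Cl2/H2O, rt; used at once
Reagents that add atoms: none
Why: The same Mannich condensation and acid-induced amine elimination should give the second acceptor, which is used fresh because its double bond can drift out of conjugation.

Step 3
Reactants: 8 phloroglucinol; 4 2,2,4,4-tetramethyl-6-(2-methylpropylidene)cyclohexane-1,3,5-trione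
Product: 10 3-(benzyloxy)-4,4,6,6-tetramethyl-2-[(1R)-2-methyl-1-(2,4,6-trihydroxyphenyl)propyl]cyclohex-2-ene-1,5-dione, via free enol adduct 9 (not isolated)
Conditions: 8 (3 equiv), 3-{[3,5-bis(trifluoromethyl)phenyl]amino}-4-{[(8S,9S)-6'-methoxycinchonan-9-yl]amino}cyclobut-3-ene-1,2-dione (10 mol%), THF, −20 °C; aqueous wash to remove excess 8; then O-benzyl-N,N'-diisopropylisourea (1.5 equiv), THF, 40 °C
Reagents that add atoms: O-benzyl-N,N'-diisopropylisourea, CC(C)NC(=NC(C)C)OCc1ccccc1
Why: In this Friedel–Crafts-type Michael addition of a phenol to an alkylidene 1,3-dione the squaramide binds the trione and the quinuclidine the phenol, so the arene attacks one face of the alkylidene and sets the (R) centre, excess 8 suppresses double alkylation, and the isourea then benzylates only the strongly acidic enol under neutral conditions, which blocks retro-Michael loss of configuration.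

Step 4
Reactants: 10 3-(benzyloxy)-4,4,6,6-tetramethyl-2-[(1R)-2-methyl-1-(2,4,6-trihydroxyphenyl)propyl]cyclohex-2-ene-1,5-dione
Product: 11 mono-silyl ether of 10 (C2–OSi(i-Pr)3; C4–OH and C6–OH free)
Conditions: TIPSCl (1.1 equiv), imidazole, DMF, 0 °C
Reagents that add atoms: chlorotri(propan-2-yl)silane, CC(C)[Si](Cl)(C(C)C)C(C)C
Why: Silylation with a bulky chlorosilane should pick the only phenol without an ortho substituent (C2–OH), since the two hydroxyls beside the arm are hindered and hydrogen-bonded to the enone.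

Step 5
Reactants: 11 mono-silyl ether of 10
Product: 12 dibenzyl ether (C2–OSi(i-Pr)3; C4–OBn; C6–OBn)
Conditions: BnBr (2.5 equiv), K2CO3, n-Bu4NI (cat.), DMF, 0 °C to rt
Reagents that add atoms: benzyl bromide, BrCc1ccccc1
Why: Williamson O-benzylation of the two equivalent phenols protects the oxygen that will later lie between the two arms while it is still accessible; the enol is already capped, so no enolate can leave in a retro-Michael step, and the aryl triisopropylsilyl ether tolerates K2CO3.

Step 6
Reactants: 12 dibenzyl ether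
Product: 13 3-(benzyloxy)-2-[(1R)-1-[2,6-bis(benzyloxy)-4-hydroxyphenyl]-2-methylpropyl]-4,4,6,6-tetramethylcyclohex-2-ene-1,5-dione
Conditions: TBAF (1.1 equiv), AcOH (1.1 equiv), THF, 0 °C
Reagents that add atoms: none
Why: Fluoride cleaves the aryl silyl ether through Si–F bond formation, the acetic acid buffer keeps the medium near neutral, and benzyl ethers and the benzyl enol ether are untouched.

Step 7
Reactants: 13 phenol with the isopropyl arm; 7 2,2,4,4-tetramethyl-6-(3-methylbutylidene)cyclohexane-1,3,5-trione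
Product: 15 bis-arm phenol with both enols benzylated (C1–H; C2–OH; C3 isobutyl arm; C4–OBn; C5 isopropyl arm; C6–OBn), via free enol adduct 14 (not isolated)
Conditions: 7 (1.05 equiv), 3-{[3,5-bis(trifluoromethyl)phenyl]amino}-4-{[(8S,9S)-6'-methoxycinchonan-9-yl]amino}cyclobut-3-ene-1,2-dione (10 mol%), CH2Cl2, −20 °C; then O-benzyl-N,N'-diisopropylisourea (1.5 equiv), 40 °C
Reagents that add atoms: O-benzyl-N,N'-diisopropylisourea, CC(C)NC(=NC(C)C)OCc1ccccc1
Why: The same catalytic Friedel–Crafts-type Michael addition now takes place ortho to the single free phenol (C1 and C3 are equivalent by rotation about the C2–C5 axis), the catalyst sets the new (R) centre independently of the remote one, any minor enantiomer of 13 is removed here as a diastereomer, and neutral isourea capping of the new enol again locks the centre.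

Step 8
Reactants: 15 bis-arm phenol
Product: 16 iodophenol (iodine at C1; C2–OH)
Conditions: NIS (1.05 equiv), CH2Cl2, −20 °C to 0 °C, dark
Reagents that add atoms: N-iodosuccinimide, O=C1CCC(=O)N1I
Why: Electrophilic aromatic iodination should occur at the only unsubstituted ring carbon, which is ortho to the free phenol, while the fully substituted, electron-poor enol ether double bonds do not compete.

Step 9
Reactants: 16 iodophenol
Product: 20 2-(trimethylsilyl)aryl triflate (C1–SiMe3; C2–OTf; C3 isobutyl arm; C4–OBn; C5 isopropyl arm; C6–OBn), via trimethylsilyl ether 17 (not isolated), via aryllithium 18 (not isolated), via lithium phenoxide 19 (not isolated)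
Conditions: HMDS, THF, 65 °C, then evaporation; t-BuLi (2.1 equiv), Et2O/THF, −100 °C to −78 °C; Tf2O (1.2 equiv), −78 °C to 0 °C
Reagents that add atoms: hexamethyldisilazane, C[Si](C)(C)N[Si](C)(C)C; trifluoromethanesulfonic anhydride, O=S(=O)(OS(=O)(=O)C(F)(F)F)C(F)(F)F
Why: This is the standard one-flask route to 2-silylaryl triflates, in which O-silylation, iodine–lithium exchange at −100 °C (expected to outrun addition to the hindered, non-enolisable carbonyls flanked by quaternary carbons), a retro-Brook 1,3 O-to-C silyl shift that can start only from the C2 oxygen because C6 carries a benzyl ether, and O-triflation of the lithium phenoxide follow one another without touching a stereocentre.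

Step 10
Reactants: 20 2-(trimethylsilyl)aryl triflate; 21 hexanoic acid
Product: 23 tetra-O-benzyl ortho-hydroxyaryl ketone (C1–CO(CH2)4CH3; C2–OH; C3 isobutyl arm; C4–OBn; C5 isopropyl arm; C6–OBn), via aryne 22 (not isolated)
Conditions: CsF (6 equiv) premixed with 21 (2 equiv), THF, sealed tube, 110–125 °C
Reagents that add atoms: none
Why: Fluoride attacks silicon and the resulting aryl anion expels triflate to give aryne 22 between C1 and C2; hexanoate oxygen adds to C2, and the C1 aryl anion then adds to the ester carbonyl through a transient four-membered alkoxide that reopens to the ortho-acyl phenoxide, so the aryl–C(=O) and aryl–O bonds form together, which is the known insertion of arynes into the C–O bond of carboxylic acids. No ring is retained and no stereocentre is created; the two benzylic centres are spectators because the enols are capped and no Lewis acid is present. The step needs regioselectivity, and the benzyloxy group at C6 supplies it: it polarises the aryne so that the nucleophile attacks the distal carbon C2 and the negative charge develops at C1 next to the electronegative oxygen, which places the acyl group between the two oxygens. Acyl transfer must also outrun protonation of the C1 anion (which would stop at the aryl hexanoate); aprotic THF at high temperature and excess CsF, which binds the acid proton, favour it.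

Step 11
Reactants: 23 tetra-O-benzyl ortho-hydroxyaryl ketone
Product: 24 target
Conditions: H2 (1 atm), 10% Pd/C, EtOAc, rt
Reagents that add atoms: none
Why: Hydrogenolysis cleaves the two aryl benzyl ethers and the two benzyl vinylogous esters under neutral conditions, so neither acid-promoted cyclodehydration of a phenol onto a syncarpic enol nor base-promoted retro-Michael epimerisation can occur, and the hydrogen-bonded aryl ketone and the tetrasubstituted enone double bonds should not be reduced.

Compound list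
1 | syncarpic acid (2,2,4,4-tetramethylcyclohexane-1,3,5-trione) | CC1(C)C(=O)CC(=O)C(C)(C)C1=O | starting material
2 | 2-methylpropanal | CC(C)C=O | starting material
3 | Mannich base, 3-hydroxy-4,4,6,6-tetramethyl-2-[2-methyl-1-(piperidin-1-yl)propyl]cyclohex-2-ene-1,5-dione (racemic, not isolated) | CC(C)C(N1CCCCC1)C1=C(O)C(C)(C)C(=O)C(C)(C)C1=O | intermediate
4 | 2,2,4,4-tetramethyl-6-(2-methylpropylidene)cyclohexane-1,3,5-trione | CC(C)C=C1C(=O)C(C)(C)C(=O)C(C)(C)C1=O | intermediate
5 | 3-methylbutanal | CC(C)CC=O | starting material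
6 | Mannich base, 3-hydroxy-4,4,6,6-tetramethyl-2-[3-methyl-1-(piperidin-1-yl)butyl]cyclohex-2-ene-1,5-dione (racemic, not isolated) | CC(C)CC(N1CCCCC1)C1=C(O)C(C)(C)C(=O)C(C)(C)C1=O | intermediate
7 | 2,2,4,4-tetramethyl-6-(3-methylbutylidene)cyclohexane-1,3,5-trione | CC(C)CC=C1C(=O)C(C)(C)C(=O)C(C)(C)C1=O | intermediate
8 | phloroglucinol (benzene-1,3,5-triol) | Oc1cc(O)cc(O)c1 | starting material
9 | 3-hydroxy-4,4,6,6-tetramethyl-2-[(1R)-2-methyl-1-(2,4,6-trihydroxyphenyl)propyl]cyclohex-2-ene-1,5-dione (not isolated) | Oc1cc(O)c([C@H](C2=C(O)C(C)(C)C(=O)C(C)(C)C2=O)C(C)C)c(O)c1 | intermediate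
10 | 3-(benzyloxy)-4,4,6,6-tetramethyl-2-[(1R)-2-methyl-1-(2,4,6-trihydroxyphenyl)propyl]cyclohex-2-ene-1,5-dione | Oc1cc(O)c([C@H](C2=C(OCc3ccccc3)C(C)(C)C(=O)C(C)(C)C2=O)C(C)C)c(O)c1 | intermediate
11 | 3-(benzyloxy)-2-[(1R)-1-{2,6-dihydroxy-4-[tri(propan-2-yl)silyloxy]phenyl}-2-methylpropyl]-4,4,6,6-tetramethylcyclohex-2-ene-1,5-dione | CC(C)[Si](C(C)C)(C(C)C)Oc1cc(O)c([C@H](C2=C(OCc3ccccc3)C(C)(C)C(=O)C(C)(C)C2=O)C(C)C)c(O)c1 | intermediate
12 | 3-(benzyloxy)-2-[(1R)-1-{2,6-bis(benzyloxy)-4-[tri(propan-2-yl)silyloxy]phenyl}-2-methylpropyl]-4,4,6,6-tetramethylcyclohex-2-ene-1,5-dione | CC(C)[Si](C(C)C)(C(C)C)Oc1cc(OCc2ccccc2)c([C@H](C2=C(OCc3ccccc3)C(C)(C)C(=O)C(C)(C)C2=O)C(C)C)c(OCc2ccccc2)c1 | intermediate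
13 | 3-(benzyloxy)-2-[(1R)-1-[2,6-bis(benzyloxy)-4-hydroxyphenyl]-2-methylpropyl]-4,4,6,6-tetramethylcyclohex-2-ene-1,5-dione | Oc1cc(OCc2ccccc2)c([C@H](C2=C(OCc3ccccc3)C(C)(C)C(=O)C(C)(C)C2=O)C(C)C)c(OCc2ccccc2)c1 | intermediate
14 | ring A phenol: C1–H, C2–OH, C3 (1R)-1-(2-hydroxy-3,3,5,5-tetramethyl-4,6-dioxocyclohex-1-en-1-yl)-3-methylbutyl, C4–OBn, C5 (1R)-1-[2-(benzyloxy)-3,3,5,5-tetramethyl-4,6-dioxocyclohex-1-en-1-yl]-2-methylpropyl, C6–OBn (not isolated) | Oc1c([C@@H](CC(C)C)C2=C(O)C(C)(C)C(=O)C(C)(C)C2=O)c(OCc2ccccc2)c([C@H](C2=C(OCc3ccccc3)C(C)(C)C(=O)C(C)(C)C2=O)C(C)C)c(OCc2ccccc2)c1 | intermediate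
15 | as 14, with the C3 arm as (1R)-1-[2-(benzyloxy)-3,3,5,5-tetramethyl-4,6-dioxocyclohex-1-en-1-yl]-3-methylbutyl | Oc1c([C@@H](CC(C)C)C2=C(OCc3ccccc3)C(C)(C)C(=O)C(C)(C)C2=O)c(OCc2ccccc2)c([C@H](C2=C(OCc3ccccc3)C(C)(C)C(=O)C(C)(C)C2=O)C(C)C)c(OCc2ccccc2)c1 | intermediate
16 | as 15, with iodine at C1 (iodophenol) | Oc1c([C@@H](CC(C)C)C2=C(OCc3ccccc3)C(C)(C)C(=O)C(C)(C)C2=O)c(OCc2ccccc2)c([C@H](C2=C(OCc3ccccc3)C(C)(C)C(=O)C(C)(C)C2=O)C(C)C)c(OCc2ccccc2)c1I | intermediate
17 | as 16, with C2–OSiMe3 (not isolated) | C[Si](C)(C)Oc1c([C@@H](CC(C)C)C2=C(OCc3ccccc3)C(C)(C)C(=O)C(C)(C)C2=O)c(OCc2ccccc2)c([C@H](C2=C(OCc3ccccc3)C(C)(C)C(=O)C(C)(C)C2=O)C(C)C)c(OCc2ccccc2)c1I | intermediate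
18 | as 17, with lithium at C1 in place of iodine (not isolated) | C[Si](C)(C)Oc1c([C@@H](CC(C)C)C2=C(OCc3ccccc3)C(C)(C)C(=O)C(C)(C)C2=O)c(OCc2ccccc2)c([C@H](C2=C(OCc3ccccc3)C(C)(C)C(=O)C(C)(C)C2=O)C(C)C)c(OCc2ccccc2)c1[Li] | intermediate
19 | lithium phenoxide with C1–SiMe3 and C2–OLi (not isolated) | [Li]Oc1c([C@@H](CC(C)C)C2=C(OCc3ccccc3)C(C)(C)C(=O)C(C)(C)C2=O)c(OCc2ccccc2)c([C@H](C2=C(OCc3ccccc3)C(C)(C)C(=O)C(C)(C)C2=O)C(C)C)c(OCc2ccccc2)c1[Si](C)(C)C | intermediate
20 | 2-(trimethylsilyl)aryl triflate of ring A: C1–SiMe3, C2–OSO2CF3, C3 (R)-isobutyl arm, C4–OBn, C5 (R)-isopropyl arm, C6–OBn, both syncarpic enols as benzyl ethers | C[Si](C)(C)c1c(OS(=O)(=O)C(F)(F)F)c([C@@H](CC(C)C)C2=C(OCc3ccccc3)C(C)(C)C(=O)C(C)(C)C2=O)c(OCc2ccccc2)c([C@H](C2=C(OCc3ccccc3)C(C)(C)C(=O)C(C)(C)C2=O)C(C)C)c1OCc1ccccc1 | intermediate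
21 | hexanoic acid | CCCCCC(=O)O | starting material
22 | aryne of ring A with the triple bond between C1 and C2 (not isolated) | C1#CC([C@@H](CC(C)C)C2=C(OCc3ccccc3)C(C)(C)C(=O)C(C)(C)C2=O)=C(OCc2ccccc2)C([C@H](C2=C(OCc3ccccc3)C(C)(C)C(=O)C(C)(C)C2=O)C(C)C)=C1OCc1ccccc1 | intermediate
23 | tetra-O-benzyl derivative of the target: C1 hexanoyl, C2–OH, C4–OBn, C6–OBn, both syncarpic enols as benzyl ethers, both arms (R) | CCCCCC(=O)c1c(O)c([C@@H](CC(C)C)C2=C(OCc3ccccc3)C(C)(C)C(=O)C(C)(C)C2=O)c(OCc2ccccc2)c([C@H](C2=C(OCc3ccccc3)C(C)(C)C(=O)C(C)(C)C2=O)C(C)C)c1OCc1ccccc1 | intermediate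
24 | target | CCCCCC(=O)c1c(O)c([C@@H](CC(C)C)C2=C(O)C(C)(C)C(=O)C(C)(C)C2=O)c(O)c([C@H](C2=C(O)C(C)(C)C(=O)C(C)(C)C2=O)C(C)C)c1O | target

Total step count: 11. Longest linear sequence: 10 steps (step 1, then steps 3 to 11).

Steps most likely to fail

Step 10 (key step). Three processes may divert the aryne: capture of C2 by a carbonyl oxygen of the neighbouring C3 arm, attack of hexanoate at C1 because the arm shields C2, and protonation of the C1 anion before acyl transfer. Fallback: starting from iodophenol 16, O-acylation with hexanoyl chloride (Et3N, DMAP, CH2Cl2, 0 °C) should give the aryl hexanoate F1. Iodine–lithium exchange (t-BuLi, Et2O/THF, −100 °C) then triggers an anionic ortho-Fries 1,3 O-to-C acyl shift, and aqueous work-up delivers ketone 23, where the route is rejoined. This path makes no aryne.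

Step 9. The organolithium may add to a dione carbonyl or deprotonate a benzylic ether position in competition with iodine–lithium exchange, or the silyl shift may be incomplete. Fallback: starting from 16, which is silylated to 17 with HMDS as in the main route, the carbon–silicon bond is made without an organolithium by palladium-catalysed coupling of the aryl iodide with hexamethyldisilane (Pd2(dba)3, 2-(di-tert-butylphosphino)biphenyl, LiOAc, DMF, 100 °C). Aqueous work-up releases the 2-(trimethylsilyl)phenol F2, and Tf2O with pyridine (CH2Cl2, 0 °C) converts it into 20, where the route is rejoined.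

Step 7. Facial selectivity at the new centre may be poor on this hindered mono-phenol, or the enolisable acceptor 7 may be lost by double-bond isomerisation under the amine catalyst. Fallback: starting from 13 and 7, the addition is run with an achiral amine (DABCO, CH2Cl2, rt), so that 14 forms together with the epimeric free enol adduct F3. Isourea capping as in the main route gives 15 and the epimeric benzyl enol ether F4, and chromatographic separation of the two diastereomers returns 15 to the route. The centre is then secured by separation instead of induction.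

Further compounds
F1 | step 10 | aryl hexanoate of 16 (C1 iodine; C2–O–CO(CH2)4CH3) | CCCCCC(=O)Oc1c([C@@H](CC(C)C)C2=C(OCc3ccccc3)C(C)(C)C(=O)C(C)(C)C2=O)c(OCc2ccccc2)c([C@H](C2=C(OCc3ccccc3)C(C)(C)C(=O)C(C)(C)C2=O)C(C)C)c(OCc2ccccc2)c1I
F2 | step 9 | 2-(trimethylsilyl)phenol (C1–SiMe3; C2–OH) | Oc1c([C@@H](CC(C)C)C2=C(OCc3ccccc3)C(C)(C)C(=O)C(C)(C)C2=O)c(OCc2ccccc2)c([C@H](C2=C(OCc3ccccc3)C(C)(C)C(=O)C(C)(C)C2=O)C(C)C)c(OCc2ccccc2)c1[Si](C)(C)C
F3 | step 7 | epimer of 14 with (S) configuration at the C3 arm | Oc1c([C@H](CC(C)C)C2=C(O)C(C)(C)C(=O)C(C)(C)C2=O)c(OCc2ccccc2)c([C@H](C2=C(OCc3ccccc3)C(C)(C)C(=O)C(C)(C)C2=O)C(C)C)c(OCc2ccccc2)c1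
F4 | step 7 | epimer of 15 with (S) configuration at the C3 arm | Oc1c([C@H](CC(C)C)C2=C(OCc3ccccc3)C(C)(C)C(=O)C(C)(C)C2=O)c(OCc2ccccc2)c([C@H](C2=C(OCc3ccccc3)C(C)(C)C(=O)C(C)(C)C2=O)C(C)C)c(OCc2ccccc2)c1
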